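The earlier runs and the new flask were computed for an exercise.

Millimoles per litre of incoming ligand against millimoles per litre of starting complex were the two amounts I held side by side.

| flask | starting complex | incoming ligand | leaving ligand | remark | time |
|---|---|---|---|---|---|
| blue | 26 mM | 80 mM | 40 mM | run made earlier |  |
| amber | 200 mM | 80 mM | 40 mM | run made earlier |  |
| winter | 20 mM | 80.0 mM | 40.0 mM |  | 2.0 h |
| midnight | 40 mM | 80.0 mM | 40.0 mM |  | 2.0 h |
| dusk | 80 mM | 80.0 mM | 40.0 mM |  | 2.0 h |
| spring | 150 mM | 80.0 mM | 40.0 mM |  | 2.0 h |

| run | time / min | complex with two exchanged / % | starting complex / % |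
|---|---|---|---|
| blue | 25.0 | 30.5 | 11.6 |
| blue | 50.0 | 26.6 | 3.7 |
| blue | 80.0 | 20.1 | 1.4 |
| blue | 90.0 | 18.5 | 1.2 |
| blue | 120 | 15.9 | 0.5 |
| amber | 25.0 | 6.2 | 48.6 |
| amber | 50.0 | 5.9 | 39.5 |
| amber | 80.0 | 5.1 | 31.6 |
| amber | 90.0 | 5.9 | 30.1 |
| amber | 120 | 6.2 | 24.8 |

(standard deviation of a reading: 0.5 percentage points)

- what was read earlier has a scatter of 0.5 percentage points, one standard deviation
- "hardly changes" means that all values lie within two and a half points (for a concentration: within two and a half percent of the largest)

- [complex with two exchanged] at the end for winter, midnight, dusk, spring, in this order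
- how the row runs (falls, then rises / hardly changes / falls all the way / rises all the way / rises, then falls)

I reckoned with 0.533 for spring: the allowance, c(incoming ligand) charged over c(starting complex) charged. A complex with two exchanged costs two ligands, so I held the allowance against two. Blue had 3.08, and its two-exchanged share fell from 30.5 % to 15.9 % between first and last reading. Amber had 0.400, and its share read 6.2 % and 6.2 % at those same readings. I read this as exchange still running onward in blue and stopped in amber.

So I committed to the following. Winter, with allowance 4.00, stays below 3.18 mM, since it should drain further than blue. Midnight and dusk reach at best blue's highest share, which gives 12.2 mM and 24.4 mM. On the short side two ligands must meet one complex, so I took the share as going with the square of the allowance; from amber that gives spring 16.5 mM. My row therefore rose, then fell.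

The forecast gave 2.8 mM, 6.5 mM, 10 mM and 11.5 mM, “levelling toward amber's 12 mM”, and its shape was rises all the way, so it parted from my row in the shape.

The flask gave 1.51 mM, 11.5 mM, 17.0 mM and 14.1 mM, so the row rises, then falls, under this scheme:

    starting complex + incoming ligand → leaving ligand + complex with one exchanged (k = 88.0 /M/h)
    complex with one exchanged + incoming ligand → leaving ligand + complex with two exchanged (k = 94.0 /M/h)
    complex with two exchanged + incoming ligand → leaving ligand + complex with three exchanged (k = 70.0 /M/h)
    complex with three exchanged + incoming ligand → leaving ligand + complex with four exchanged (k = 43.0 /M/h)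
    leaving ligand + starting complex → side product (k = 7.90 /M/h)

Spring held 0 % of its incoming ligand at 2.00 h, and its two-exchanged complex still stood at 9.39 % at 20.0 h. Its exchanges per complex charged, counted over the forms with one to four exchanged, came to 0.533, against the allowance of 0.533. The row turned at c(starting complex) 78 mM, an allowance of 1.02.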